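Readings and results were generated by integration from invented constants; the scatter is artificial.

Add E and J at the last reading of Saturday's run, and 46.5% of the J charged is left over, standing in neither column.

the same everywhere: X 80 mM
- Wednesday's: J 0.65 M; temperature −25 °C; run made earlier
- Saturday's: J 0.79 M; temperature −5 °C; run made earlier
- delta: J 0.50 M; temperature −20 °C; time 20 min
- theta: J 1.0 M; temperature 10 °C; time 20 min

| run | time / min | E / % | J / % |
|---|---|---|---|
| Wednesday's | 2.50 | 4.1 | 83.0 |
| Wednesday's | 5.00 | 10.8 | 70.3 |
| Wednesday's | 8.00 | 17.3 | 57.9 |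
| Wednesday's | 10.0 | 21.8 | 51.6 |
| Saturday's | 0.667 | 9.3 | 64.0 |
| Saturday's | 2.00 | 25.9 | 29.4 |
| Saturday's | 3.00 | 32.8 | 18.6 |
| Saturday's | 5.00 | 41.8 | 11.7 |

(scatter of a reading: 0.3 percentage points)



- the flask that ends with the higher amount of E, in percent of the J charged, or "neither" when 2 percentage points or less lies between them (delta / theta / neither)
- final E, as a percentage of the J charged, in delta
- final E, as a percentage of the J charged, in theta

Keep the books on J. The leftover is the first entry. In Saturday's run it reads 48.6% at 3.00 min and 46.5% at 5.00 min, a fall of 2.1 percentage points against a scatter of 0.6 points on such a difference. So I book it as a loan that pays back into J, not as a loss. Its size against J at that last reading is the ratio Q = 3.97, and I carry this reading over to delta and theta, which is a guess.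

The second entry is E. Take the gain in E over the mean J between late readings, with c_X the same in all runs, and you have a pseudo-first-order constant k: 0.297 min⁻¹ in Saturday's run and 0.0361 min⁻¹ in Wednesday's. That is an activation energy of 58.3 kJ mol⁻¹, so k is 0.0631 min⁻¹ in delta and 1.19 min⁻¹ in theta.

If E is fed from J while the leftover trades with J, then J and leftover together empty with the pool half-life, ln 2 times (one plus Q) over k: 54.7 min in delta, 2.90 min in theta.

Delta's pool half-life exceeds its time, so iterate. Let J fall exponentially to its end share, which is what E leaves divided by one plus Q, and put the log-mean J back into k times time. From E at nil the rounds give 62.8%, 45.0%, 51.0%, 49.1%. The books for delta close near E 49.1%, J 10.2%, leftover 40.7%. Theta has 6.89 half-lives, so I reckon E near 99.2%, and theta ends higher.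

The forecast says delta, with 50% (42% to 58%) in delta and 39% (27% to 52%) in theta, on the grounds of “a faster side loss whose activity dies away”. On theta I part from it.

The flasks give theta, with 52.3% in delta and 95.3% in theta, where 3.18% stood as G at 20.0 min.

    J + X → D (k = 1.20 L mol⁻¹ min⁻¹, Ea = 50.0 kJ mol⁻¹)
    D ⇌ X + E (K = 6.80 M, k = 0.840 min⁻¹, Ea = 61.0 kJ mol⁻¹, ΔH = 1.00 kJ mol⁻¹)
    J ⇌ G (K = 2.10, k = 0.0680 min⁻¹, Ea = 71.0 kJ mol⁻¹, ΔH = 14.0 kJ mol⁻¹)
    (constants at −20 °C)

Put the pool half-life to use on J plus G. In theta, 17.3% at 10.0 min reckons down to 1.59% at 20.0 min, and the flask held 3.72%. In delta, 45.8% at 20.0 min reckons down to 4.68% at 200 min, and the flask held 2.18%.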